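**Retrosynthetic overview**
1. C6–C7 (acyl–alkyl): (E)-hex-3-enedioic acid 1, as its dichloride 2, and 1-bromohexadecane 3, as Grignard reagent 4, give keto acid chloride 5 and, after methanolysis, the open-chain C22 β,γ-unsaturated keto ester 6.
2. C3–O and C6–O together (the dienol + O2 [4+2] of the presumed biogenesis, with a chiral enamine standing in for the dienol): 6 → dienamine 7 → singlet-oxygen adduct 8 → peroxy hemiketal 9; C3 is set here.
3. C6–OMe: 9 → peroxycarbenium ion 10 → reversible methanol capture to the C6 epimer 11 and chondrillin 12.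
4. Ring order: the 1,2-dioxine is the only ring and is closed in the oxygenation (line 2), before the ketal oxygen is exchanged.

Assumption: in step 2 whichever pseudo-enantiomer of the amine is shown by analysis to give attack on the C3 Re face (3R) is the one used.

Step 1
Reactants: 1 (E)-hex-3-enedioic acid (3.0 equiv); 3 1-bromohexadecane (1.0 equiv)
Product: 6 methyl (E)-6-oxodocos-3-enoate, via (E)-hex-3-enedioyl dichloride 2 (not isolated), via hexadecylmagnesium bromide 4 (not isolated), via (E)-6-oxodocos-3-enoyl chloride 5 (not isolated)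
Conditions: 1, (COCl)2, DMF (cat.), CH2Cl2, 0 °C → rt, evaporate; 3, Mg, THF, rt (separate flask); 4 added to 2, Fe(acac)3 (3 mol%), THF, −78 °C; then MeOH, pyridine, −78 °C → 0 °C
Reagents that add atoms: oxalyl chloride (O=C(Cl)C(Cl)=O); magnesium ([Mg]); methanol (CO)
Why: Acid chloride formation followed by Fe(acac)3-catalysed acylation of an alkyl Grignard reagent (iron-catalysed ketone synthesis), which at −78 °C outruns both deprotonation of the activated CH2 groups and addition to the new ketone; the threefold excess of 2 makes monoacylation dominant on statistical grounds, methanolysis of the remaining COCl group gives the ester (the surplus of 2 is quenched by the same methanol and removed on silica), no stereocentre is formed and the E geometry is carried over from 1.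

Step 2
Reactants: 6 methyl (E)-6-oxodocos-3-enoate
Product: 9 methyl 2-[(3R)-6-hexadecyl-6-hydroxy-3,6-dihydro-1,2-dioxin-3-yl]acetate, via dienamine 7 (not isolated), via peroxy aminal 8 (not isolated)
Conditions: 9-amino-9-deoxy-epi-quinidine or -epi-quinine (20 mol%, one pseudo-enantiomer, chosen for the required 3R configuration), CF3CO2H (40 mol%), tetraphenylporphyrin (1 mol%), O2 (bubbling), white LED, CH2Cl2, 0 °C; then rapid SiO2 filtration at 0 °C
Reagents that add atoms: dioxygen (O=O); 9-amino-9-deoxy-epi-quinidine or -epi-quinine (C=CC1CN2CCC1CC2C(N)c3ccnc4ccc(OC)cc34); water (O)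
Why: Proposed new method: condensation of the ketone with the primary amine and loss of the doubly activated C5–H (α to the iminium and allylic) gives the linear 1-aminodiene 7 rather than the C7 enamine, and singlet oxygen, the fastest partner for an electron-rich s-cis diene, adds suprafacially across C3 and C6 in a hetero-Diels–Alder [4+2] cycloaddition (the amine-activated counterpart of the dienol + O2 event of the biogenesis) to give 8, which the water of condensation cleaves under the trifluoroacetate buffer to 9 (both C6 anomers) with release of the catalyst; C3 is set in the cycloaddition, O2 entering on the C3 Re face that, with the chosen pseudo-enantiomer, lies under the protonated quinuclidinium (hydrogen-bond steering of the electrophile, the quinoline shielding the other face), which gives 3R; the closest known reaction types are the dienamine [4+2]/γ-amination of enals with azodicarboxylates, the amine-catalysed α-oxygenation of aldehydes and ketones with singlet oxygen, the γ-oxygenation of steroidal dienamines, and the [4+2] addition of singlet oxygen to photo-generated dienols that gives 3,6-dihydro-1,2-dioxin-3-ols.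

Step 3
Reactants: 9 methyl 2-[(3R)-6-hexadecyl-6-hydroxy-3,6-dihydro-1,2-dioxin-3-yl]acetate
Product: 12 chondrillin [methyl 2-((3R,6S)-6-hexadecyl-6-methoxy-3,6-dihydro-1,2-dioxin-3-yl)acetate], via peroxycarbenium ion 10 (not isolated), via 6-epi-chondrillin 11 (not isolated)
Conditions: MeOH, TsOH·H2O (5 mol%), 0 °C → rt, to equilibrium; NaHCO3; SiO2 (12 collected); the unpurified 11-rich remainder returned to MeOH, TsOH·H2O, two to three cycles
Reagents that add atoms: methanol (CO)
Why: Acid-catalysed ketalisation (SN1 exchange of OH for OMe) through the allylic peroxycarbenium ion 10 leaves the C3 centre and the O–O bond untouched; methanol adds reversibly to both faces of 10 in roughly equal amounts, so 11 and 12 form together and interconvert through 10, and C6 is fixed by taking 12 (6S, OMe trans to the C3 side chain) off on silica after each equilibration and returning the 11-rich remainder to the same acid, which funnels the material to 12.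

**Compound list**
1 | (E)-hex-3-enedioic acid | OC(=O)C/C=C/CC(=O)O | starting material
2 | (E)-hex-3-enedioyl dichloride | ClC(=O)C/C=C/CC(Cl)=O | intermediate
3 | 1-bromohexadecane | CCCCCCCCCCCCCCCCBr | starting material
4 | hexadecylmagnesium bromide | CCCCCCCCCCCCCCCC[Mg]Br | intermediate
5 | (E)-6-oxodocos-3-enoyl chloride | CCCCCCCCCCCCCCCCC(=O)C/C=C/CC(Cl)=O | intermediate
6 | methyl (E)-6-oxodocos-3-enoate | CCCCCCCCCCCCCCCCC(=O)C/C=C/CC(=O)OC | intermediate
7 | methyl (3E,5Z)-6-(9-deoxy-epi-quinidin- or -epi-quinin-9-ylamino)docosa-3,5-dienoate (dienamine; the structures of 7, 8 and the free catalyst do not show the hand of the amine) | C=CC1CN2CCC1CC2C(N/C(CCCCCCCCCCCCCCCC)=C\C=C\CC(=O)OC)c3ccnc4ccc(OC)cc34 | intermediate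
8 | methyl 2-[(3R,6S)-6-hexadecyl-6-(9-deoxy-epi-quinidin- or -epi-quinin-9-ylamino)-3,6-dihydro-1,2-dioxin-3-yl]acetate (peroxy aminal; hexadecyl cis to the C3 side chain) | C=CC1CN2CCC1CC2C(N[C@]5(CCCCCCCCCCCCCCCC)C=C[C@@H](CC(=O)OC)OO5)c3ccnc4ccc(OC)cc34 | intermediate
9 | methyl 2-[(3R)-6-hexadecyl-6-hydroxy-3,6-dihydro-1,2-dioxin-3-yl]acetate (peroxy hemiketal; both C6 anomers) | CCCCCCCCCCCCCCCCC1(O)C=C[C@@H](CC(=O)OC)OO1 | intermediate
10 | (3R)-6-hexadecyl-3-(2-methoxy-2-oxoethyl)-3H-1,2-dioxin-1-ium (peroxycarbenium ion) | CCCCCCCCCCCCCCCCC1=[O+]O[C@H](CC(=O)OC)C=C1 | intermediate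
11 | methyl 2-[(3R,6R)-6-hexadecyl-6-methoxy-3,6-dihydro-1,2-dioxin-3-yl]acetate (6-epi-chondrillin; OMe cis to the C3 side chain) | CCCCCCCCCCCCCCCC[C@]1(OC)C=C[C@@H](CC(=O)OC)OO1 | intermediate
12 | methyl 2-[(3R,6S)-6-hexadecyl-6-methoxy-3,6-dihydro-1,2-dioxin-3-yl]acetate (chondrillin) | CCCCCCCCCCCCCCCC[C@@]1(OC)C=C[C@@H](CC(=O)OC)OO1 | target

Total step count: 3
Longest linear sequence: 3 steps (1 or 3 → 6 → 9 → 12)

**Steps most likely to fail, most risky first**

Risk 1, step 2. The asymmetric dienamine/singlet-oxygen cycloaddition is untested. It may give [2+2] cleavage of the enamine, catalyst oxidation, amine-induced Kornblum–DeLaMare opening of the peroxide, or low ee. The fallback sets out from 6 and comes back at 12. A catalytic amount of DBU in CH2Cl2 moves the double bond of 6 into conjugation with the ketone to give methyl (E)-6-oxodocos-4-enoate F5. Irradiation of this enone through Pyrex under O2 with tetraphenylporphyrin (CH2Cl2, 0 °C) brings about E/Z isomerisation, photoenolisation by 1,5-hydrogen shift to the (Z)-dienol and the same [4+2] uptake of singlet oxygen, now without a chiral controller. It gives 9 as a 1:1 mixture with its mirror image, methyl 2-[(3S)-6-hexadecyl-6-hydroxy-3,6-dihydro-1,2-dioxin-3-yl]acetate F6. Ketalisation exactly as in step 3 gives 12 and 11, each with its enantiomer, F7 and F8. The diastereomers are separated on silica and the 11/F8 fraction is re-equilibrated. Preparative HPLC of the 12/F7 fraction on amylose tris(3,5-dimethylphenylcarbamate) removes F7 and delivers enantiopure 12. The same column polishes material of incomplete ee from the main route.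

Risk 2, step 3. The sulfonic acid may fragment the peroxide, or the equilibrium may hold too little of the 6S epimer. The fallback sets out from 6 and comes back at 12. The step-2 oxygenation is run in CH2Cl2/MeOH 4:1 over 3 Å molecular sieves, so that the protonated aminal 8 is cleaved by methanol instead of water. The C6–N bond ionises to 10 under the ammonium trifluoroacetate buffer alone and the catalyst is turned over by methanolysis. 12 and 11 are then obtained directly and separated as before, and the isolated hemiketal 9 never meets a sulfonic acid. No new compound is made (F0).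

Risk 3, step 1. The monoacylation is statistical and the β,γ-unsaturated bis-acid chloride is base-sensitive. The fallback sets out from 1 and 3 and comes back at 6. Fischer esterification of 1 (MeOH, H2SO4 cat.) gives dimethyl (E)-hex-3-enedioate F1. One equivalent of dilute aqueous NaOH in THF at 0 °C gives the half ester (E)-6-methoxy-6-oxohex-3-enoic acid F2. Steglich coupling with ethanethiol (DCC, DMAP) gives the thioester methyl (E)-6-(ethylsulfanyl)-6-oxohex-3-enoate F3. Zinc insertion into 3 (Zn dust, LiCl, THF, 50 °C) gives hexadecylzinc bromide F4. Fukuyama coupling of F3 with F4 (PdCl2(PPh3)2 5 mol%, toluene/THF, rt) then gives 6 with no statistical step, no acid chloride and no basic organometallic.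

**Further compounds**
F1 | step 1 | dimethyl (E)-hex-3-enedioate | COC(=O)C/C=C/CC(=O)OC
F2 | step 1 | (E)-6-methoxy-6-oxohex-3-enoic acid | COC(=O)C/C=C/CC(=O)O
F3 | step 1 | methyl (E)-6-(ethylsulfanyl)-6-oxohex-3-enoate | CCSC(=O)C/C=C/CC(=O)OC
F4 | step 1 | hexadecylzinc bromide | CCCCCCCCCCCCCCCC[Zn]Br
F5 | step 2 | methyl (E)-6-oxodocos-4-enoate | CCCCCCCCCCCCCCCCC(=O)/C=C/CCC(=O)OC
F6 | step 2 | methyl 2-[(3S)-6-hexadecyl-6-hydroxy-3,6-dihydro-1,2-dioxin-3-yl]acetate (enantiomer of 9) | CCCCCCCCCCCCCCCCC1(O)C=C[C@H](CC(=O)OC)OO1
F7 | step 2 | methyl 2-[(3S,6R)-6-hexadecyl-6-methoxy-3,6-dihydro-1,2-dioxin-3-yl]acetate | CCCCCCCCCCCCCCCC[C@]1(OC)C=C[C@H](CC(=O)OC)OO1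
F8 | step 2 | methyl 2-[(3S,6S)-6-hexadecyl-6-methoxy-3,6-dihydro-1,2-dioxin-3-yl]acetate | CCCCCCCCCCCCCCCC[C@@]1(OC)C=C[C@H](CC(=O)OC)OO1
F0 | step 3 | none | none
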